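Counting reagent is the easy step: a mono adduct has taken one, a bis adduct two, and substrate gone but not found as mono adduct is bis adduct.

| setting | noon | midnight | flask |
|---|---|---|---|
| substrate | 0.21 M | 0.21 M | 0.21 M |
| reagent | 0.11 M | 0.17 M | 0.110 M |
| remark | the very flask that is asked about, followed so far | run made earlier |  |
| time |  |  | 12 min |

| run | time / min | mono adduct / % | substrate / % |
|---|---|---|---|
| noon | 0.250 | 2.0 | 98.6 |
| noon | 0.667 | 4.4 | 95.4 |
| noon | 1.33 | 7.6 | 91.7 |
| noon | 2.00 | 10.0 | 89.9 |
| noon | 3.00 | 12.5 | 85.7 |
| noon | 4.00 | 13.2 | 83.5 |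
| midnight | 0.667 | 6.7 | 93.2 |
| midnight | 1.00 | 9.1 | 89.7 |
| midnight | 2.00 | 14.1 | 84.1 |
| midnight | 3.00 | 16.6 | 79.3 |
| midnight | 5.00 | 18.6 | 73.5 |
| midnight | 8.00 | 21.4 | 68.7 |

(scatter of a reading: 0.5 percentage points)

* equivalents of reagent to substrate, everything else as given, that leave most mono adduct at 12 min
* the amount of mono adduct then, in percent of the substrate charged
* the amount of mono adduct with the amounts as given

- the numbers in the tables scatter by 0.5 percentage points (one standard deviation)
- steps that have been proposed: reagent <-> dormant form; reagent + mono adduct -> bis adduct + by-product; substrate + reagent -> mono adduct + by-product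

To whoever takes over the noon flask: at 4.00 min it holds 83.5% substrate and 13.2% mono adduct. At 3.00 min it has put 0.307 of its reagent charge into adducts, and the midnight run 0.306. So the fraction follows time, not charge, as in a pseudo-first-order loss of reagent.

I therefore join noon at 4.00 min, 0.378, to midnight at 8.00 min, 0.509. Each equal stretch adds 0.346 of the stretch before, which gives 0.554 at 12 min. This is the spent share, the part of the reagent charge gone into adducts.

Per substrate charged that is 0.290, and the midnight run at that spending reads 17.5% mono adduct, so expect that. The midnight run, charged with more reagent, holds 21.4% mono adduct and 9.90% bis adduct at 8.00 min.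

The forecast gives 18.8%, and 25.5% at 1.2 equiv: “The optimum is flat.”

The flask gives 17.7%, and 23.9% at 1.31 equiv.

    reagent ⇌ dormant form (K = 13.4, k = 0.00196 s⁻¹)
    reagent + mono adduct → bis adduct + by-product (k = 0.0243 M⁻¹ s⁻¹)
    substrate + reagent → mono adduct + by-product (k = 0.0113 M⁻¹ s⁻¹)

By-product at 12.0 min makes the spent share 0.561. Applied to the neighbour flask with 0.44 M reagent, 0.554 predicts 0.244 M by-product, and it holds 0.236 M. The flask has not come to rest at 12.0 min: 0.0431 M dormant form remains, though its falling back barely counts by then. At 120 min the spent share reaches 0.756, with mono adduct 20.5%, bis adduct 9.56%, substrate 69.9% and dormant form still 0.0260 M.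

The numbers in the tables are calculated on assumed constants, noise included.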